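The route rests on cutting the bond between C2 of the dihydropyranone ring C and C1′ of ring B. The feature exploited is that C2 is the β-carbon of the C4 ketone (C2–C3–C4=O). At the chromone level, with C2=C3 in place, it becomes a flat, electrophilic, prochiral carbon. A rhodium-catalysed asymmetric 1,4-addition of 4-(geranyloxy)phenylboronic acid to 5,7-diacetoxychromone then joins both halves, saturates C2–C3 and sets the (S)-centre in one operation. The precursor is an achiral γ-pyrone whose acetates mask the ring-A phenols and sharpen the acceptor. Each partner needs one step from purchased material, and neutral deacetylation ends the route.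

Key step: step 3

Remark: C2 of the target is (S) (O1 > C1′ > C3 > H), the configuration of the natural flavanones. Compounds 1, 2 and 4 are taken as catalogue compounds.

Step 1
Reactants: 1 4-hydroxyphenylboronic acid; 2 geranyl bromide
Product: 3 4-(geranyloxy)phenylboronic acid
Conditions: K2CO3 (2 equiv), DMF, rt
Reagents that add atoms: none
Why: Williamson ether synthesis, in which the phenoxide formed by K2CO3 displaces the primary allylic bromide by SN2 with the E-alkene untouched, while the boronic acid is only bound reversibly as boronate and is recovered on aqueous work-up.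

Step 2
Reactants: 4 5,7-dihydroxychromone
Product: 6 5,7-diacetoxychromone, via 7-acetoxy-5-hydroxychromone 5 (not isolated)
Conditions: Ac2O (3 equiv), pyridine, DMAP (5 mol %), CH2Cl2, rt
Reagents that add atoms: acetic anhydride CC(=O)OC(C)=O
Why: DMAP-catalysed O-acylation (nucleophilic catalysis), in which the free 7-OH reacts first and the chelated 5-OH follows with excess anhydride, the γ-pyrone being inert to these conditions.

Step 3
Reactants: 3 4-(geranyloxy)phenylboronic acid; 6 5,7-diacetoxychromone
Product: 9 (2S)-5,7-diacetoxy-4′-(geranyloxy)flavanone, via aryl-rhodium(I) species 7 (not isolated), via rhodium oxa-π-allyl enolate 8 (not isolated)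
Conditions: [RhCl(C2H4)2]2 (1.5 mol %), (S)-MeO-F12-BIPHEP (3.3 mol %), aq. KOH (3 mol %, only to turn Rh–Cl into Rh–OH), 3 (2 equiv), toluene/H2O 10:1, 30 °C
Reagents that add atoms: none
Why: Hayashi–Miyaura reaction, here the known rhodium-catalysed asymmetric 1,4-addition of arylboronic acids to chromones: transmetalation of 3 to the Rh–OH complex gives aryl-rhodium 7, C2=C3 of 6 coordinates and inserts syn into the Rh–aryl bond to give the oxa-π-allyl enolate 8, and water protonates C3 and returns Rh–OH. No ring is closed, since ring C is already present and only C2 and C3 go from sp2 to sp3. The one new stereocentre, C2, is fixed in the insertion by the C2-symmetric (S)-biaryl bisphosphine, which should leave only the Re face of C2 open, by analogy with 2-cyclohexenone, where (S)-biaryl bisphosphines give the spatially equivalent (S)-product; the (R)-ligand is equally available should the sense prove opposite. Site selectivity comes from the substrate: C2=C3 is the only conjugated, 1,2-disubstituted alkene, whereas the two trisubstituted geranyl alkenes neither bind nor insert and the allyl aryl ether is not ionised by Rh(I) at this temperature. The acetates switch off the donation of O5 and O7 into C4=O, which makes C2 more electrophilic, and they block the 5-OH/C4=O chelate, which would tie up rhodium as an acetylacetonate-like complex. Because no free base remains and the temperature is low, retro-oxa-Michael opening of 9 (racemisation), loss of acetate and a second, 1,2-addition to the new ketone should be suppressed.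

Step 4
Reactants: 9 (2S)-5,7-diacetoxy-4′-(geranyloxy)flavanone
Product: 11 (2S)-4′-O-geranylnaringenin (target), via (2S)-5-monoacetate 10 (not isolated)
Conditions: NH4OAc (10 equiv), MeOH/THF/H2O, rt to 40 °C
Reagents that add atoms: none
Why: Ammonium-acetate-buffered methanolysis of aryl acetates (transesterification near pH 7), which cleaves the 7-ester and then the 5-ester in a medium that is neither basic enough to open ring C by a retro-oxa-Michael reaction, so that C2 keeps its configuration, nor acidic enough to touch the geranyl ether or its alkenes.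

Compound list
1 | 4-hydroxyphenylboronic acid | OB(O)c1ccc(O)cc1 | starting material
2 | geranyl bromide, (2E)-1-bromo-3,7-dimethylocta-2,6-diene | CC(C)=CCC/C(C)=C/CBr | starting material
3 | 4-(geranyloxy)phenylboronic acid, 4-{[(2E)-3,7-dimethylocta-2,6-dien-1-yl]oxy}phenylboronic acid | CC(C)=CCC/C(C)=C/COc1ccc(B(O)O)cc1 | intermediate
4 | 5,7-dihydroxychromone, 5,7-dihydroxy-4H-chromen-4-one | O=c1ccoc2cc(O)cc(O)c12 | starting material
5 | 7-acetoxy-5-hydroxychromone | CC(=O)Oc1cc(O)c2c(=O)ccoc2c1 | intermediate
6 | 5,7-diacetoxychromone, 4-oxo-4H-chromene-5,7-diyl diacetate | CC(=O)Oc1cc(OC(C)=O)c2c(=O)ccoc2c1 | intermediate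
7 | [4-(geranyloxy)phenyl]rhodium(I) species (bisphosphine on Rh not drawn) | CC(C)=CCC/C(C)=C/COc1ccc([Rh])cc1 | intermediate
8 | rhodium(I) oxa-π-allyl enolate of 9, (2S), drawn O-bound (bisphosphine on Rh not drawn) | CC(C)=CCC/C(C)=C/COc1ccc([C@@H]2C=C(O[Rh])c3c(OC(C)=O)cc(OC(C)=O)cc3O2)cc1 | intermediate
9 | (2S)-5,7-diacetoxy-4′-(geranyloxy)flavanone | CC(C)=CCC/C(C)=C/COc1ccc([C@@H]2CC(=O)c3c(OC(C)=O)cc(OC(C)=O)cc3O2)cc1 | intermediate
10 | (2S)-5-acetoxy-7-hydroxy-4′-(geranyloxy)flavanone | CC(C)=CCC/C(C)=C/COc1ccc([C@@H]2CC(=O)c3c(OC(C)=O)cc(O)cc3O2)cc1 | intermediate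
11 | (2S)-2-(4-{[(2E)-3,7-dimethylocta-2,6-dien-1-yl]oxy}phenyl)-5,7-dihydroxy-2,3-dihydro-4H-chromen-4-one, (2S)-4′-O-geranylnaringenin | CC(C)=CCC/C(C)=C/COc1ccc([C@@H]2CC(=O)c3c(O)cc(O)cc3O2)cc1 | target

Total step count: 4. Longest linear sequence: 3 steps (step 1 or step 2, then steps 3 and 4).

Steps most likely to fail

Step 3. Carborhodation of the vinylogous ester may be too slow, so that protodeboronation of the electron-rich boronic acid consumes the nucleophile. The facial selectivity may also be insufficient, and traces of rhodium hydride could begin to isomerise the allylic ether. The fallback separates bond formation from stereocontrol.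
- It sets out from 3 and 6. The more active achiral catalyst [Rh(OH)(cod)]2 in dioxane/H2O should give racemic 5,7-diacetoxy-4′-(geranyloxy)flavanone F1.
- A kinetic resolution by Noyori–Ikariya transfer hydrogenation follows ([Cp*RhCl((R,R)-TsDPEN)], HCO2H/Et3N, EtOAc, stopped near half conversion).
- This should reduce only the (2R)-ketone, because hydride delivery to the 4R carbinol is matched there with the preferred cis addition. The product is (2R,4R)-cis-5,7-diacetoxy-4′-(geranyloxy)flavan-4-ol F2.
- Chromatography then returns the untouched (S)-ketone, and the route is rejoined at 9.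

Step 4. Ring C may open and reclose reversibly by a retro-oxa-Michael reaction once phenoxides form, which erodes the enantiomeric purity. The solvolysis may also stall at the hindered peri ester on C5. The fallback changes the class of protecting group to fluoride-labile silyl ethers.
- It sets out from 4. TBSCl/imidazole/DMF should give 5,7-bis(tert-butyldimethylsilyloxy)chromone F3.
- Addition of 3 under the conditions of step 3 should give (2S)-5,7-bis(tert-butyldimethylsilyloxy)-4′-(geranyloxy)flavanone F4.
- Et3N·3HF in THF at 0 °C, a weakly acidic fluoride source, should cleave both aryl silyl ethers, and the route is rejoined at 11.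

Step 1. The electron-rich phenoxide-boronate may protodeboronate during the alkylation, the bromide may be consumed at boron-bound oxygen, or material may be lost on isolating the boronic acid/boroxine mixture. The fallback introduces boron after the ether is made.
- It sets out from 2. Alkylation of purchased 4-bromophenol (K2CO3, acetone, reflux) should give 1-bromo-4-(geranyloxy)benzene F5.
- n-BuLi (THF, −78 °C) should give 4-(geranyloxy)phenyllithium F6.
- B(OiPr)3 traps it as lithium [4-(geranyloxy)phenyl]triisopropoxyborate F7.
- Cold dilute HCl hydrolyses this, and the route is rejoined at 3.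

Further compounds
F1 | step 3 | racemic 5,7-diacetoxy-4′-(geranyloxy)flavanone | CC(C)=CCC/C(C)=C/COc1ccc(C2CC(=O)c3c(OC(C)=O)cc(OC(C)=O)cc3O2)cc1
F2 | step 3 | (2R,4R)-cis-5,7-diacetoxy-4′-(geranyloxy)flavan-4-ol | CC(C)=CCC/C(C)=C/COc1ccc([C@H]2C[C@@H](O)c3c(OC(C)=O)cc(OC(C)=O)cc3O2)cc1
F3 | step 4 | 5,7-bis(tert-butyldimethylsilyloxy)chromone | CC(C)(C)[Si](C)(C)Oc1cc(O[Si](C)(C)C(C)(C)C)c2c(=O)ccoc2c1
F4 | step 4 | (2S)-5,7-bis(tert-butyldimethylsilyloxy)-4′-(geranyloxy)flavanone | CC(C)=CCC/C(C)=C/COc1ccc([C@@H]2CC(=O)c3c(O[Si](C)(C)C(C)(C)C)cc(O[Si](C)(C)C(C)(C)C)cc3O2)cc1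
F5 | step 1 | 1-bromo-4-(geranyloxy)benzene | CC(C)=CCC/C(C)=C/COc1ccc(Br)cc1
F6 | step 1 | 4-(geranyloxy)phenyllithium | CC(C)=CCC/C(C)=C/COc1ccc([Li])cc1
F7 | step 1 | lithium [4-(geranyloxy)phenyl]triisopropoxyborate | [Li+].CC(C)=CCC/C(C)=C/COc1ccc([B-](OC(C)C)(OC(C)C)OC(C)C)cc1
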